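**Retrosynthetic overview**

1. In labdane numbering (decalin C1–C10, chain C11–C16 on C9, C17 on C8, C18/C19 on C4, C20 on C10) the target is an A/B-cis decalin. H-5, CH3-20, C-11 and CH3-17 all lie on its convex face and the C8 acetate on the concave face, so only C5 needs a catalyst and C10, C9 and C8 are relayed from it by convex-face C–C bond formation.
2. C8–C17 is cut last: tertiary acetate ⇐ CH3MgBr addition to the 17-nor-8-ketone with acetylation of the alkoxide in the same flask.
3. Key disconnection, one pot: C10–C20 and C9–C11. Conjugate methylation of a Δ9(10)-8-oxo-octalone sets quaternary C10 cis to H-5, and the enolate is alkylated at C9 by the intact C11–C16 iodide (C13 from methyl hydrogen (R)-3-methylglutarate).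
4. Octalone ⇐ enantioselective β,γ→α,β isomerisation (sets C5) of the Birch product of 6-methoxy-1,1-dimethyltetralin ⇐ 6-methoxy-1-tetralone (its C=O becomes the C4 gem-dimethyl carbon).
5. Ring order: no ring is closed. Ring A is the saturated ring of the tetralone and ring B (C5–C10) is its anisole ring, dearomatised in step 2.

Key step: step 6

Remark: the SMILES encodes (5R,8R,9R,10S,13S), with H-5 cis to CH3-20, i.e. the A/B-cis C5 epimer of the labdanolic acid series; the route is built for exactly this configuration.

Step 1
Reactants: 1 6-methoxy-3,4-dihydronaphthalen-1(2H)-one (6-methoxy-1-tetralone)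
Product: 2 6-methoxy-1,1-dimethyl-1,2,3,4-tetrahydronaphthalene
Conditions: Me2Zn, TiCl4 (gives Me2TiCl2, 2 equiv), CH2Cl2, −30 → 0 °C
Reagents that add atoms: dimethylzinc, C[Zn]C
Why: Reetz geminal dimethylation, in which Me2TiCl2 adds CH3 to the ketone and the titanium alkoxide ionises to the p-methoxybenzylic cation that takes the second CH3, so the C=O becomes the gem-dimethyl carbon C4; no stereocentre is formed.

Step 2
Reactants: 2 6-methoxy-1,1-dimethyl-1,2,3,4-tetrahydronaphthalene
Product: 4 5,5-dimethyl-3,4,5,6,7,8-hexahydronaphthalen-2(1H)-one, via dihydroanisole enol ether 3 (not isolated)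
Conditions: Li, NH3(l), THF, t-BuOH, −33 °C; then oxalic acid, MeOH–H2O, rt
Reagents that add atoms: water, O
Why: Birch reduction should give the 2,5-dihydroanisole with the tetrasubstituted ring-fusion alkene left in place, and mild enol-ether hydrolysis should give the unconjugated β,γ-enone without moving the double bond, as in 19-nor-steroid chemistry; 4 is achiral.

Step 3
Reactants: 4 5,5-dimethyl-3,4,5,6,7,8-hexahydronaphthalen-2(1H)-one
Product: 5 (4aR)-5,5-dimethyl-4,4a,5,6,7,8-hexahydronaphthalen-2(3H)-one
Conditions: 9-amino-9-deoxy-epi-cinchona primary amine (10 mol %; the quinine- or quinidine-derived antipode that gives 4aR), ArCO2H co-catalyst (20 mol %), toluene, −20 °C → rt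
Reagents that add atoms: none
Why: Primary-amine/acid-catalysed enantioselective β,γ→α,β isomerisation of a Birch-derived cyclohex-3-enone, in which the iminium is deprotonated at C1 to a dienamine and the catalyst delivers H+ to one face of the γ-carbon C4a, which sets C5 (labdane numbering) as the only catalyst-controlled ring stereocentre.

Step 4
Reactants: 6 (R)-5-methoxy-3-methyl-5-oxopentanoic acid (methyl hydrogen (R)-3-methylglutarate)
Product: 8 (S)-4-methyloxan-2-one, via hydroxy acid 7 (not isolated)
Conditions: LiBH4, THF, 0 °C → rt; then 2 M HCl, rt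
Reagents that add atoms: none
Why: Chemoselective LiBH4 reduction of the ester beside the inert lithium carboxylate, then lactonisation of the δ-hydroxy acid on acidification; the stereocentre is not touched (R→S is only a change of CIP priorities) and reducing this carbonyl gives the C13 configuration of the target.

Step 5
Reactants: 8 (S)-4-methyloxan-2-one
Product: 10 methyl (R)-5-iodo-3-methylpentanoate, via silyl ester 9 (not isolated)
Conditions: Me3SiCl, NaI, MeCN, 60 °C; then MeOH, 60 °C
Reagents that add atoms: sodium iodide, [Na+].[I-]; methanol, CO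
Why: Lactone cleavage by Me3SiI (SN2 attack of iodide on the primary O–CH2 carbon of the silylated lactone) followed by methanolysis and HI-catalysed Fischer esterification; the stereocentre is not involved (S→R is again a priority change).

Step 6
Reactants: 5 (4aR)-5,5-dimethyl-4,4a,5,6,7,8-hexahydronaphthalen-2(3H)-one; 10 methyl (R)-5-iodo-3-methylpentanoate
Product: 12 methyl (3S)-3-methyl-5-[(1R,4aR,8aS)-5,5,8a-trimethyl-2-oxodecahydronaphthalen-1-yl]pentanoate, via lithium enolate 11 (not isolated)
Conditions: Me2CuLi (from MeLi and CuI, 1.2 equiv), Et2O, −20 → 0 °C; then HMPA, THF, 10 (2 equiv), −20 °C → rt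
Reagents that add atoms: lithium dimethylcuprate, [Li+].C[Cu-]C (made from methyllithium, [Li]C, and CuI)
Why: Conjugate addition–enolate alkylation (vicinal dialkylation, a three-component coupling) that closes no ring, since both rings are already in 5, and makes the C10–C20 and C9–C11 bonds. The cuprate should transfer CH3 to the β-carbon C10 on the face trans to the bulky C4-bearing substituent on the neighbouring C5, as cuprates do with Δ1(8a)-2-octalones and 4-substituted cyclohexenones, so C5 controls C10 and H-5 and CH3-20 end cis (A/B-cis fusion). The regiodefined C8(OLi)=C9 enolate 11 should then be alkylated by SN2 at C9 with the primary iodide 10 from the convex β-face, axially and anti to the axial C1H2 of ring A, so C5/C10 control C9 and C-11 ends cis to CH3-20. C13 comes in unchanged with 10. The step needs C- over O-alkylation and mono-alkylation at C9 without enolate equilibration to C7; the soft iodide, the HMPA-activated lithium enolate, the absence of a proton source and the excess of 10 are meant to secure this, and the ester of 10 should survive because SN2 at the primary iodide is faster than Claisen attack.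

Step 7
Reactants: 12 methyl (3S)-3-methyl-5-[(1R,4aR,8aS)-5,5,8a-trimethyl-2-oxodecahydronaphthalen-1-yl]pentanoate
Product: 14 methyl (3S)-5-[(1R,2R,4aR,8aS)-2-acetoxy-2,5,5,8a-tetramethyldecahydronaphthalen-1-yl]-3-methylpentanoate, via bromomagnesium alkoxide 13 (not isolated)
Conditions: MeMgBr, CeCl3, THF, −78 °C; then Ac2O, DMAP, −78 °C → rt
Reagents that add atoms: methylmagnesium bromide, C[Mg]Br; acetic anhydride, CC(=O)OC(C)=O
Why: Cerium-mediated Grignard 1,2-addition in which CH3 should attack C8 along the equatorial trajectory on the convex β-face, the axial α-trajectory being blocked by the syn-axial C1H2 of ring A, so C9/C10 control C8 (8β-CH3, 8α-O); the ketone reacts faster than the methyl ester at −78 °C and the hindered tertiary alkoxide is acetylated in the same flask.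

Step 8
Reactants: 14 methyl (3S)-5-[(1R,2R,4aR,8aS)-2-acetoxy-2,5,5,8a-tetramethyldecahydronaphthalen-1-yl]-3-methylpentanoate
Product: 15 (3S)-5-[(1R,2R,4aR,8aS)-2-acetoxy-2,5,5,8a-tetramethyldecahydronaphthalen-1-yl]-3-methylpentanoic acid
Conditions: LiOH, THF–H2O, 0 °C → rt; then aq. HCl to pH 3
Reagents that add atoms: lithium hydroxide, [Li+].[OH-]
Why: Saponification (BAc2) of the unhindered primary-chain methyl ester, while the axial tertiary acetate at C8 hydrolyses far more slowly, so no stereocentre and no other group should be disturbed.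

**Compound list**

1 | 6-methoxy-3,4-dihydronaphthalen-1(2H)-one | COc1ccc2C(=O)CCCc2c1 | starting material
2 | 6-methoxy-1,1-dimethyl-1,2,3,4-tetrahydronaphthalene | COc1ccc2c(c1)CCCC2(C)C | intermediate
3 | 6-methoxy-1,1-dimethyl-1,2,3,4,5,8-hexahydronaphthalene (not isolated) | COC1=CCC2=C(C1)CCCC2(C)C | intermediate
4 | 5,5-dimethyl-3,4,5,6,7,8-hexahydronaphthalen-2(1H)-one | O=C1CCC2=C(C1)CCCC2(C)C | intermediate
5 | (4aR)-5,5-dimethyl-4,4a,5,6,7,8-hexahydronaphthalen-2(3H)-one | O=C1C=C2CCCC(C)(C)[C@H]2CC1 | intermediate
6 | (R)-5-methoxy-3-methyl-5-oxopentanoic acid (methyl hydrogen (R)-3-methylglutarate) | COC(=O)C[C@H](C)CC(=O)O | starting material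
7 | (S)-5-hydroxy-3-methylpentanoic acid (not isolated) | OCC[C@H](C)CC(=O)O | intermediate
8 | (S)-4-methyloxan-2-one | O=C1C[C@@H](C)CCO1 | intermediate
9 | trimethylsilyl (R)-5-iodo-3-methylpentanoate (not isolated) | C[Si](C)(C)OC(=O)C[C@@H](C)CCI | intermediate
10 | methyl (R)-5-iodo-3-methylpentanoate | COC(=O)C[C@@H](C)CCI | intermediate
11 | lithium (4aR,8aS)-5,5,8a-trimethyl-3,4,4a,5,6,7,8,8a-octahydronaphthalen-2-olate (not isolated) | [Li]OC1=C[C@@]2(C)CCCC(C)(C)[C@H]2CC1 | intermediate
12 | methyl (3S)-3-methyl-5-[(1R,4aR,8aS)-5,5,8a-trimethyl-2-oxodecahydronaphthalen-1-yl]pentanoate | O=C1CC[C@@H]2C(C)(C)CCC[C@]2(C)[C@H]1CC[C@H](C)CC(=O)OC | intermediate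
13 | bromomagnesium alkoxide of methyl (3S)-5-[(1R,2R,4aR,8aS)-2-hydroxy-2,5,5,8a-tetramethyldecahydronaphthalen-1-yl]-3-methylpentanoate (not isolated) | Br[Mg]O[C@]1(C)CC[C@@H]2C(C)(C)CCC[C@]2(C)[C@H]1CC[C@H](C)CC(=O)OC | intermediate
14 | methyl (3S)-5-[(1R,2R,4aR,8aS)-2-acetoxy-2,5,5,8a-tetramethyldecahydronaphthalen-1-yl]-3-methylpentanoate | CC(=O)O[C@]1(C)CC[C@@H]2C(C)(C)CCC[C@]2(C)[C@H]1CC[C@H](C)CC(=O)OC | intermediate
15 | (3S)-5-[(1R,2R,4aR,8aS)-2-acetoxy-2,5,5,8a-tetramethyldecahydronaphthalen-1-yl]-3-methylpentanoic acid | CC(=O)O[C@]1(C)CC[C@@H]2C(C)(C)CCC[C@]2(C)[C@H]1CC[C@H](C)CC(=O)O | target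

**Step count**

Total: 8 steps. Longest linear sequence: 6 steps (1, 2, 3, 6, 7, 8); steps 4 and 5 make the side-chain iodide.

**Steps most likely to fail**

Step 6. The hindered enolate next to the new quaternary C10 may react too slowly with the unactivated iodide. Proton transfer between product ketone and enolate would then scramble the enolate (alkylation at C7, dialkylation) or return the unalkylated ketone; a sluggish conjugate addition is the second weak point. The fallback replaces the SN2 alkylation by an aldol reaction and a deoxygenation; it sets out from 5 and 10 and returns at 12. Kornblum oxidation of 10 (DMSO, NaHCO3, 100 °C) should give methyl (S)-3-methyl-5-oxopentanoate F1. The enolate from Me2CuLi addition to 5 is transmetalated with ZnCl2 and trapped at −78 °C with F1, a conjugate addition–aldol sequence that is fast even for hindered enolates, to give β-hydroxy ketone F2 as a mixture of carbinol epimers. Both epimers are converted with 1,1'-thiocarbonyldiimidazole into the imidazolyl thiocarbonate F3, and Barton–McCombie deoxygenation (Bu3SnH, AIBN, toluene, 90 °C) removes the C11 oxygen and should converge both epimers on 12.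

Step 3. The γ-protonation has to take place at a ring-fusion carbon next to the quaternary C4, so the enantioselectivity may be low or the conversion may stall, and 5 may slowly racemise by re-forming the dienamine. The fallback is a kinetic resolution; it sets out from 4 and returns at 5. Isomerisation with HCl in MeOH should give the racemic enone F4, and Luche reduction (NaBH4, CeCl3, MeOH) the racemic allylic alcohol F5. Lipase-catalysed acylation (Amano PS or CAL-B, vinyl acetate) is stopped near half conversion, and the acetate F6 of the (4aS) series is separated from the unreacted (4aR)-alcohol F7. If the enzyme prefers the other enantiomer, the acetate is the wanted fraction and is methanolysed to F7. Oxidation of F7 with MnO2 should give 5.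

Step 7. The methyl nucleophile may attack C8 with poor facial selectivity, because the axial C-11 chain on C9 also hinders the β-face, which would give the C8 epimer; enolisation of the hindered ketone is the second weak point. The fallback puts the new carbon equatorial under thermodynamic control; it sets out from 12 and returns at 15. A Corey–Chaykovsky reaction with dimethylsulfoxonium methylide (Me3S(O)I, NaH, DMSO), in which betaine formation is reversible, should give the spiro-epoxide methyl (13S)-8α,17-epoxy-5β-labdan-15-oate F8 with the CH2 on the β-face. LiEt3BH (THF, 0 °C) opens the epoxide at CH2 and reduces the ester to give (13S)-5β-labdane-8α,15-diol F9. TEMPO/NaOCl/NaClO2 oxidises only the primary alcohol to (13S)-8α-hydroxy-5β-labdan-15-oic acid F10. Ac2O, DMAP and Et3N, followed by aqueous pyridine to cleave the mixed anhydride, should give 15.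

**Further compounds**

F1 | step 6 | methyl (S)-3-methyl-5-oxopentanoate | COC(=O)C[C@@H](C)CC=O
F2 | step 6 | methyl (3S)-5-hydroxy-3-methyl-5-[(1S,4aR,8aS)-5,5,8a-trimethyl-2-oxodecahydronaphthalen-1-yl]pentanoate (both carbinol epimers) | O=C1CC[C@@H]2C(C)(C)CCC[C@]2(C)[C@H]1C(O)C[C@H](C)CC(=O)OC
F3 | step 6 | O-(1H-imidazol-1-ylcarbonothioyl) derivative of F2 | O=C1CC[C@@H]2C(C)(C)CCC[C@]2(C)[C@H]1C(OC(=S)n1ccnc1)C[C@H](C)CC(=O)OC
F4 | step 3 | rac-5,5-dimethyl-4,4a,5,6,7,8-hexahydronaphthalen-2(3H)-one | O=C1C=C2CCCC(C)(C)C2CC1
F5 | step 3 | rac-5,5-dimethyl-2,3,4,4a,5,6,7,8-octahydronaphthalen-2-ol | OC1C=C2CCCC(C)(C)C2CC1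
F6 | step 3 | (4aS)-5,5-dimethyl-2,3,4,4a,5,6,7,8-octahydronaphthalen-2-yl acetate | CC(=O)OC1C=C2CCCC(C)(C)[C@@H]2CC1
F7 | step 3 | (4aR)-5,5-dimethyl-2,3,4,4a,5,6,7,8-octahydronaphthalen-2-ol | OC1C=C2CCCC(C)(C)[C@H]2CC1
F8 | step 7 | methyl (13S)-8α,17-epoxy-5β-labdan-15-oate (spiro-oxirane at C8, O on the α-face) | O1C[C@]12CC[C@@H]3C(C)(C)CCC[C@]3(C)[C@H]2CC[C@H](C)CC(=O)OC
F9 | step 7 | (13S)-5β-labdane-8α,15-diol | O[C@]1(C)CC[C@@H]2C(C)(C)CCC[C@]2(C)[C@H]1CC[C@H](C)CCO
F10 | step 7 | (13S)-8α-hydroxy-5β-labdan-15-oic acid | O[C@]1(C)CC[C@@H]2C(C)(C)CCC[C@]2(C)[C@H]1CC[C@H](C)CC(=O)O
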